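## Structural features

The target is a depside of two benzene rings with no stereocentre. Ring A is a 2,4-dihydroxy-6-(2-oxononyl)benzoyl unit, ring B is methyl 2,4-dihydroxy-6-(2-oxononyl)benzoate, and the carboxyl carbon of ring A is esterified by the oxygen on C4 of ring B. Each ring carries a CH2–C(=O)–heptyl chain ortho to its carboxyl carbon, so both carbonyl carbons sit between two ortho substituents. Three phenols are free; the C2 hydroxyl of each ring is hydrogen-bonded to the neighbouring ester carbonyl, whereas the C4 hydroxyl of ring A is not. The fragile parts are the aryl ester link, which is an activated ester, and the two 2-oxoalkyl benzoate units. In these the ketone enol can close onto the adjacent ester to give a 3-heptylisocoumarin, and in ring A that closure would expel ring B. The real difficulty is the union of the halves: acylation of a phenol by a doubly ortho-substituted benzoic acid is slow, and acyl activation invites the lactone closure. The key step uses the fact that C4 of ring B lies between two unsubstituted carbons (C3 and C5). Boron can be placed there by sterically governed C–H borylation, and the bond is then made between C4 of ring B and the carboxylate oxygen of ring A, away from the crowded acyl carbon.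

## Logic of the disconnections

16 from 14 by way of 15. The three benzylic O–CH2 bonds on the phenols and the two dioxolanes are the last bonds to be cleaved. The phenols must be masked because free phenols would be arylated in the copper step. The ketones must be masked because a free keto acid or keto ester lactonizes. On ring B the C2 oxygen carries a 3,5-dimethylbenzyl group instead of a methyl group. A methyl ether would need a boron trihalide at the end, which would open the dioxolanes and drive the freed ketones onto the esters. A plain benzyl group would be borylated on its own ring. In the 3,5-dimethylbenzyl ring every C–H has two ortho neighbours, so the group is inert to the iridium catalyst and leaves by hydrogenolysis together with the benzyl ethers of ring A. The forward demand is neutral hydrogenolysis followed by only dilute acid.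

14 from 7 and 13. The bond between C4 of ring B and the ester oxygen is cut. This gives two fragments of similar size, each four steps from a commercial toluate, and the hindered acyl carbon of 7 is never activated. The forward step must be an oxidative copper coupling in which the carboxylate is the only nucleophile, and the dioxolanes must survive Lewis-acidic copper.

13 from 11 by way of 12. The C4–B bond is traced back to a C–H bond. Pre-functionalization of ring B is avoided and the position is dictated by sterics alone. The forward step needs a catalyst that ignores every other C–H bond and a boronate cleavage that uses no strong acid.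

11 from 10, and 10 from 9 and 2. The dioxolane is removed and the bond between the benzylic carbon and the ketone carbon is cut. Lateral metalation of the ortho-toluate turns the methyl group into the nucleophile and 2 delivers the whole eight-carbon acyl chain in one step. The ketalization must run under aprotic, cold conditions so that the keto ester does not lactonize.

9 from 8. The O–CH2 bond of the ring B ether is cut, which leads back to a commercial salicylate. The alkylation must overcome the hydrogen bond of the phenol to the ester.

7 from 6, 6 from 5, 5 from 4 and 2, and 4 from 3. The same three operations are applied to ring A, preceded by the cut of the two O-benzyl bonds and followed by cleavage of the methyl ester. The demand is hydrolysis at a doubly ortho-substituted ester under base alone, with liberation of the acid by a weak acid.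

2 from 1. The amide C–N bond is cut. The acyl donor is thereby set to the oxidation level that stops at the ketone.

## Other disconnections considered

Alternative 1: The cut is the C1–C6 bond of ring A, which unfolds ring A into a linear chain on the ring B oxygen. In the forward step the aryl 3,5,7-trioxo ester A2 would cyclize under mild base. Its C2 methylene adds to the C7 ketone, and dehydration and enolization give A1, which is the same compound as 15. A2 would come from an acylketene trapped at the C4 hydroxyl of the ring B diol A3.

- In its favour: ring A appears with both phenols free and needs no protecting group, and the depside ester is formed at an unhindered aliphatic acyl carbon. On protecting-group economy this plan is better than the chosen one, and on avoiding the hindered acylation it is its equal.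
- Against it: A2 is an aryl ester of a β-keto acid, and phenoxide is a good leaving group. Claisen-type attack of the C6 methylene on the ester carbonyl, or pyrone formation, would therefore expel ring B, and nothing in the substrate enforces the aldol mode. A2 also has four enolizable positions and a multi-step chain to assemble.
- Comparison: the chosen plan fixes the site of the link by the position of boron and does not depend on competition between cyclization modes. Because A3 and the chain must both be built, the step count is not expected to be lower.

Alternative 2: The cuts are the aryl–CH2 bond at C6 and the aryl–carboxyl bond at C1 of ring B. In the forward step fluoride would release 3,5-bis(benzyloxy)benzyne from the silyl triflate A5. The carbanion of A6 adds at the aryne carbon remote from the neighbouring benzyloxy group, the aryl anion attacks one ester carbonyl, and the four-membered alkoxide fragments to the homophthalate A4. The "3,5" locants of the trivial name count from the acetic acid side chain; the unambiguous name of A4 is methyl 2,4-bis(benzyloxy)-6-(2-methoxy-2-oxoethyl)benzoate.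

- In its favour: two C–C bonds form in one mild step without strong base, which is better than lateral lithiation for base-sensitive substrates. The alkoxy group directs the regiochemistry as reliably as the ester directs lateral metalation, so the two are equal on that point.
- Against it: the depside bond is not addressed at all. The aliphatic ester of A4 must be distinguished from the aromatic one and turned into the heptyl ketone over several steps, where lateral acylation with 2 does this in one. The two benzyl ethers on C2 and C4 are not differentiated, so the link would again be made by acylating a phenol with a hindered acid. A5 needs a multi-step synthesis.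
- Comparison: the plan is longer and leaves the central problem unsolved.

Alternative 3: The cuts are the C1–C2 and C5–C6 bonds of ring A. In the forward step the diene A9 would add to the ring B aryl alkynoate A8. The CH2 terminus of the diene bonds to the alkyne carbon that bears the side chain and the acetal carbon bonds to the carbon that bears the ester. Loss of methanol and of the silyl group gives A7.

- In its favour: the ester link is formed before ring A exists, at an unhindered alkynoic acid, so it avoids the hindered acylation as well as the chosen plan does. The polarization of diene and ynoate should control the regiochemistry, and the C4 phenol of ring A arrives free.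
- Against it: a β-alkyl ynoate is a sluggish dienophile and would need heating with a moisture-sensitive diene. The propargylic CH2 next to the dioxolane can isomerize to an allene. The C2 oxygens of both rings end as methyl ethers, so the last step would need a boron trihalide in the presence of dioxolanes or ketones, the situation the chosen plan was redesigned to avoid. A8 requires a ring B phenol and an alkynoic acid, each from a separate sequence.
- Comparison: step economy is at best equal and the end game is weaker.

Key step: step 10

Assumption: methyl 2-hydroxy-6-methylbenzoate, 3,5-dimethylbenzyl bromide, benzyl bromide, N,O-dimethylhydroxylamine hydrochloride and bis(pinacolato)diboron are taken as purchasable, and a dialkyl ketone dioxolane is taken to survive an extraction at pH 5 and a urea-buffered Cu(OTf)2 coupling.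

## Steps

Step 1
Reactants: 1 octanoyl chloride
Product: 2 N-methoxy-N-methyloctanamide
Conditions: MeNHOMe·HCl, K2CO3, EtOAc/H2O, 0 °C to rt
Reagents that add atoms: N,O-dimethylhydroxylamine hydrochloride, CNOC.Cl
Why: Schotten–Baumann acylation of the amine by the acid chloride; the Weinreb amide is the acyl donor that stops at the ketone stage in steps 3 and 7.

Step 2
Reactants: 3 methyl 2,4-dihydroxy-6-methylbenzoate
Product: 4 methyl 2,4-bis(benzyloxy)-6-methylbenzoate
Conditions: BnBr, K2CO3, n-Bu4NI (cat.), DMF, 60 °C
Reagents that add atoms: benzyl bromide, BrCc1ccccc1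
Why: Williamson ether synthesis; warming should also alkylate the hydrogen-bonded C2 hydroxyl, and the benzyl ethers tolerate the strong base, the ketalization and the copper step that follow.

Step 3
Reactants: 4 methyl 2,4-bis(benzyloxy)-6-methylbenzoate; 2 N-methoxy-N-methyloctanamide
Product: 5 methyl 2,4-bis(benzyloxy)-6-(2-oxononyl)benzoate
Conditions: LiN(iPr)2 (2 equiv), THF, −78 °C; then 2, −78 to 0 °C; aq. NH4Cl
Reagents that add atoms: none
Why: Lateral lithiation of the ortho-toluate gives an ester-stabilized benzylic anion that adds to the Weinreb amide. The chelated tetrahedral adduct should persist until the quench, so neither double addition nor enolization of the acidic product ketone is expected.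

Step 4
Reactants: 5 methyl 2,4-bis(benzyloxy)-6-(2-oxononyl)benzoate
Product: 6 methyl 2,4-bis(benzyloxy)-6-[(2-heptyl-1,3-dioxolan-2-yl)methyl]benzoate
Conditions: TMSOCH2CH2OTMS, TMSOTf (cat.), CH2Cl2, −78 to −20 °C; pyridine quench
Reagents that add atoms: 1,2-bis(trimethylsilyloxy)ethane, C[Si](C)(C)OCCO[Si](C)(C)C
Why: Noyori ketalization; the aprotic, cold conditions avoid the protic acid and heat that would drive enol lactonization of the keto ester to an isocoumarin.

Step 5
Reactants: 6 methyl 2,4-bis(benzyloxy)-6-[(2-heptyl-1,3-dioxolan-2-yl)methyl]benzoate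
Product: 7 2,4-bis(benzyloxy)-6-[(2-heptyl-1,3-dioxolan-2-yl)methyl]benzoic acid
Conditions: KOH, DMSO/H2O, 90 °C; then AcOH to pH 5, 0 °C
Reagents that add atoms: potassium hydroxide, [K+].[OH-]
Why: Saponification of a hindered ester by poorly solvated hydroxide in DMSO; benzyl ethers and the dioxolane are inert to base, and the acid is freed with a weak acid to spare the dioxolane.

Step 6
Reactants: 8 methyl 2-hydroxy-6-methylbenzoate
Product: 9 methyl 2-[(3,5-dimethylbenzyl)oxy]-6-methylbenzoate
Conditions: 3,5-dimethylbenzyl bromide, K2CO3, DMF, 60 °C
Reagents that add atoms: 3,5-dimethylbenzyl bromide, Cc1cc(C)cc(CBr)c1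
Why: Williamson ether synthesis; the group is chosen because all C–H bonds of its ring are flanked by two substituents, which should make it inert in step 9, and because it is removed by hydrogenolysis like a benzyl ether.

Step 7
Reactants: 9 methyl 2-[(3,5-dimethylbenzyl)oxy]-6-methylbenzoate; 2 N-methoxy-N-methyloctanamide
Product: 10 methyl 2-[(3,5-dimethylbenzyl)oxy]-6-(2-oxononyl)benzoate
Conditions: LiN(iPr)2 (2 equiv), THF, −78 °C; then 2, −78 to 0 °C; aq. NH4Cl
Reagents that add atoms: none
Why: Lateral lithiation and Weinreb acylation as in step 3; the ring methyl ortho to the ester is far more acidic than the methyl groups or the OCH2 of the ether.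

Step 8
Reactants: 10 methyl 2-[(3,5-dimethylbenzyl)oxy]-6-(2-oxononyl)benzoate
Product: 11 methyl 2-[(3,5-dimethylbenzyl)oxy]-6-[(2-heptyl-1,3-dioxolan-2-yl)methyl]benzoate
Conditions: TMSOCH2CH2OTMS, TMSOTf (cat.), CH2Cl2, −78 to −20 °C; pyridine quench
Reagents that add atoms: 1,2-bis(trimethylsilyloxy)ethane, C[Si](C)(C)OCCO[Si](C)(C)C
Why: Noyori ketalization as in step 4; the dioxolane removes the acidic keto methylene before the borylation and the copper step.

Step 9
Reactants: 11 methyl 2-[(3,5-dimethylbenzyl)oxy]-6-[(2-heptyl-1,3-dioxolan-2-yl)methyl]benzoate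
Product: 13 {3-[(3,5-dimethylbenzyl)oxy]-5-[(2-heptyl-1,3-dioxolan-2-yl)methyl]-4-(methoxycarbonyl)phenyl}boronic acid, via pinacol boronate 12 (not isolated)
Conditions: B2pin2 (1.0 equiv), [Ir(OMe)(cod)]2 (1.5 mol %), 4,4′-di-tert-butyl-2,2′-bipyridine (3 mol %), THF, 60 °C; evaporate; NaIO4, NH4OAc, acetone/H2O, rt
Reagents that add atoms: bis(pinacolato)diboron, CC1(C)OB(OC1(C)C)B1OC(C)(C)C(C)(C)O1; water, O
Why: Iridium-catalysed aromatic C–H borylation through a trivalent iridium tris(boryl) complex is governed by sterics and should take C4–H, the only ring hydrogen without an ortho neighbour. Every C–H of the 3,5-dimethylbenzyl ring is flanked twice, as in mesitylene, and should stay untouched. Buffered periodate then cleaves the pinacol ester oxidatively without acid, so the dioxolane is spared.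

Step 10
Reactants: 7 2,4-bis(benzyloxy)-6-[(2-heptyl-1,3-dioxolan-2-yl)methyl]benzoic acid; 13 {3-[(3,5-dimethylbenzyl)oxy]-5-[(2-heptyl-1,3-dioxolan-2-yl)methyl]-4-(methoxycarbonyl)phenyl}boronic acid
Product: 14 3-[(3,5-dimethylbenzyl)oxy]-5-[(2-heptyl-1,3-dioxolan-2-yl)methyl]-4-(methoxycarbonyl)phenyl 2,4-bis(benzyloxy)-6-[(2-heptyl-1,3-dioxolan-2-yl)methyl]benzoate
Conditions: Cu(OTf)2 (0.4 equiv), urea (1 equiv), 13 (1.5 equiv), 4 Å MS, EtOAc, air, 60 °C
Reagents that add atoms: none
Why: The carboxylate of 7 binds divalent copper and the aryl group of 13 is transferred from boron to copper. Oxidation by a second divalent copper or by oxygen gives a trivalent copper aryl carboxylate, and reductive elimination forms the bond between C4 of ring B and the carboxylate oxygen; air reoxidizes the monovalent copper released. The closest known reaction type is the Chan–Lam O-arylation of carboxylic acids with arylboronic acids under Cu(OTf)2 and urea. No ring is closed and no stereocentre is formed. Site selectivity is fixed by the carbon–boron bond set in step 9. Chemoselectivity follows from the protection pattern: all phenols are ethers, so the carboxylate is the only heteroatom nucleophile. The reaction occurs at oxygen, one atom away from the two ortho substituents that shield the acyl carbon, and the acid is never converted into an acylating agent, so the lactone closure onto the neighbouring masked ketone is not opened. Urea and molecular sieves temper the Lewis acidity of the copper salt to protect the dioxolanes, and the excess of 13 offsets loss of boron by protodeboronation or homocoupling.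

Step 11
Reactants: 14 3-[(3,5-dimethylbenzyl)oxy]-5-[(2-heptyl-1,3-dioxolan-2-yl)methyl]-4-(methoxycarbonyl)phenyl 2,4-bis(benzyloxy)-6-[(2-heptyl-1,3-dioxolan-2-yl)methyl]benzoate
Product: 16 3-hydroxy-4-(methoxycarbonyl)-5-(2-oxononyl)phenyl 2,4-dihydroxy-6-(2-oxononyl)benzoate (CNP0110390.0), via triphenol bis-dioxolane 15 (not isolated)
Conditions: H2 (1 atm), Pd/C, THF, rt; filter; then 1 M aq. HCl, THF, rt
Reagents that add atoms: water, O
Why: Hydrogenolysis cleaves the two benzyl ethers and the 3,5-dimethylbenzyl ether under neutral conditions that leave the aryl ester, the methyl ester and the dioxolanes alone. Dilute aqueous acid at room temperature then hydrolyses both dioxolanes, and no Lewis acid is present that could promote lactonization of the freed ketones onto the esters.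

## Compound list

1 | octanoyl chloride | CCCCCCCC(=O)Cl | starting material
2 | N-methoxy-N-methyloctanamide | CCCCCCCC(=O)N(C)OC | intermediate
3 | methyl 2,4-dihydroxy-6-methylbenzoate | Cc1cc(O)cc(O)c1C(=O)OC | starting material
4 | methyl 2,4-bis(benzyloxy)-6-methylbenzoate | Cc1cc(OCc2ccccc2)cc(OCc2ccccc2)c1C(=O)OC | intermediate
5 | methyl 2,4-bis(benzyloxy)-6-(2-oxononyl)benzoate | CCCCCCCC(=O)Cc1cc(OCc2ccccc2)cc(OCc2ccccc2)c1C(=O)OC | intermediate
6 | methyl 2,4-bis(benzyloxy)-6-[(2-heptyl-1,3-dioxolan-2-yl)methyl]benzoate | CCCCCCCC1(OCCO1)Cc1cc(OCc2ccccc2)cc(OCc2ccccc2)c1C(=O)OC | intermediate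
7 | 2,4-bis(benzyloxy)-6-[(2-heptyl-1,3-dioxolan-2-yl)methyl]benzoic acid | CCCCCCCC1(OCCO1)Cc1cc(OCc2ccccc2)cc(OCc2ccccc2)c1C(=O)O | intermediate
8 | methyl 2-hydroxy-6-methylbenzoate | Cc1cccc(O)c1C(=O)OC | starting material
9 | methyl 2-[(3,5-dimethylbenzyl)oxy]-6-methylbenzoate | Cc1cccc(OCc2cc(C)cc(C)c2)c1C(=O)OC | intermediate
10 | methyl 2-[(3,5-dimethylbenzyl)oxy]-6-(2-oxononyl)benzoate | CCCCCCCC(=O)Cc1cccc(OCc2cc(C)cc(C)c2)c1C(=O)OC | intermediate
11 | methyl 2-[(3,5-dimethylbenzyl)oxy]-6-[(2-heptyl-1,3-dioxolan-2-yl)methyl]benzoate | CCCCCCCC1(OCCO1)Cc1cccc(OCc2cc(C)cc(C)c2)c1C(=O)OC | intermediate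
12 | methyl 2-[(3,5-dimethylbenzyl)oxy]-6-[(2-heptyl-1,3-dioxolan-2-yl)methyl]-4-(4,4,5,5-tetramethyl-1,3,2-dioxaborolan-2-yl)benzoate | CCCCCCCC1(OCCO1)Cc1cc(B2OC(C)(C)C(C)(C)O2)cc(OCc2cc(C)cc(C)c2)c1C(=O)OC | intermediate
13 | {3-[(3,5-dimethylbenzyl)oxy]-5-[(2-heptyl-1,3-dioxolan-2-yl)methyl]-4-(methoxycarbonyl)phenyl}boronic acid | CCCCCCCC1(OCCO1)Cc1cc(B(O)O)cc(OCc2cc(C)cc(C)c2)c1C(=O)OC | intermediate
14 | 3-[(3,5-dimethylbenzyl)oxy]-5-[(2-heptyl-1,3-dioxolan-2-yl)methyl]-4-(methoxycarbonyl)phenyl 2,4-bis(benzyloxy)-6-[(2-heptyl-1,3-dioxolan-2-yl)methyl]benzoate | CCCCCCCC1(OCCO1)Cc1cc(OCc2ccccc2)cc(OCc2ccccc2)c1C(=O)Oc1cc(OCc2cc(C)cc(C)c2)c(C(=O)OC)c(CC2(CCCCCCC)OCCO2)c1 | intermediate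
15 | 3-hydroxy-5-[(2-heptyl-1,3-dioxolan-2-yl)methyl]-4-(methoxycarbonyl)phenyl 2,4-dihydroxy-6-[(2-heptyl-1,3-dioxolan-2-yl)methyl]benzoate | CCCCCCCC1(OCCO1)Cc1cc(O)cc(O)c1C(=O)Oc1cc(O)c(C(=O)OC)c(CC2(CCCCCCC)OCCO2)c1 | intermediate
16 | 3-hydroxy-4-(methoxycarbonyl)-5-(2-oxononyl)phenyl 2,4-dihydroxy-6-(2-oxononyl)benzoate | CCCCCCCC(=O)Cc1cc(OC(=O)c2c(O)cc(O)cc2CC(=O)CCCCCCC)cc(O)c1C(=O)OC | target

## Step count and least certain steps

Total: 11 steps. Longest linear sequence: 6 steps (steps 2, 3, 4, 5, 10 and 11 from 3; the ring B branch, steps 6 to 11 from 8, is equally long).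

Step 10 (key step). Transmetalation and reductive elimination with a bulky, electron-rich carboxylate may be slow, so that protodeboronation or oxidative hydroxylation of the boronic acid consumes it first. The Lewis-acidic copper salt may also open a dioxolane, or the electron-rich acid may lose carbon dioxide. The fallback gives up the aryl C–O bond formation and makes the acyl C–O bond. It sets out from 13 and 7 and returns at 14. Compound 13 is oxidized with H2O2 in THF/H2O to the phenol methyl 2-[(3,5-dimethylbenzyl)oxy]-4-hydroxy-6-[(2-heptyl-1,3-dioxolan-2-yl)methyl]benzoate F1. Compound 7 is converted under neutral conditions with 1-chloro-N,N,2-trimethylprop-1-en-1-amine in CH2Cl2 at 0 °C into 2,4-bis(benzyloxy)-6-[(2-heptyl-1,3-dioxolan-2-yl)methyl]benzoyl chloride F2. F2 is used at once with the sodium phenoxide of F1 (NaH, THF, 0 °C) to give 14.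

Step 9. The periodate cleavage of the pinacol ester may stall, or boron may be lost by protodeboronation during the aqueous stage, and the crude boronic acid is hard to purify; a small amount of benzylic borylation is a lesser concern. The fallback sets out from 12, which is then isolated by chromatography, and returns at 13. Treatment with KHF2 in aqueous methanol should give the crystalline salt potassium {3-[(3,5-dimethylbenzyl)oxy]-5-[(2-heptyl-1,3-dioxolan-2-yl)methyl]-4-(methoxycarbonyl)phenyl}trifluoroborate F3. F3 is purified by precipitation and hydrolysed with LiOH in aqueous acetonitrile at room temperature to 13; the hindered methyl ester should not be touched under these conditions.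

Step 5. Attack of hydroxide on the doubly ortho-substituted ester carbonyl may be too slow below temperatures that degrade the substrate. On acidification the dioxolane next to the new carboxyl group may open and close to a lactone. The fallback moves the forcing hydrolysis to a stage without a dioxolane and unveils the acid by zerovalent palladium chemistry. It sets out from 4 and returns at 7.

- Compound 4 is saponified (KOH, DMSO/H2O, 100 °C) to 2,4-bis(benzyloxy)-6-methylbenzoic acid F4.
- Alkylation of its carboxylate with allyl bromide and K2CO3 in DMF gives prop-2-en-1-yl 2,4-bis(benzyloxy)-6-methylbenzoate F5.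
- Lateral lithiation and acylation with 2 as in step 3 gives prop-2-en-1-yl 2,4-bis(benzyloxy)-6-(2-oxononyl)benzoate F6.
- Noyori ketalization as in step 4 gives prop-2-en-1-yl 2,4-bis(benzyloxy)-6-[(2-heptyl-1,3-dioxolan-2-yl)methyl]benzoate F7.
- Pd(PPh3)4 and morpholine in THF at room temperature transfer the allyl group to the amine and give 7.

Step 11. The acid stage may cause lactonization of a freed ketone enol onto the neighbouring ester, which in ring A would cleave the depside. Hydrogenolysis of the ether flanked by the ester may also be sluggish. The fallback reverses the order so that the free phenolic product never meets acid. It sets out from 14 and returns at 16. Dilute aqueous HCl in THF removes both dioxolanes while the phenols are still protected and gives 3-[(3,5-dimethylbenzyl)oxy]-4-(methoxycarbonyl)-5-(2-oxononyl)phenyl 2,4-bis(benzyloxy)-6-(2-oxononyl)benzoate F8. F8 is purified and then hydrogenolysed (H2, Pd/C, EtOAc, rt) to 16 under neutral conditions.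

## Further compounds

F1 | step 10 | methyl 2-[(3,5-dimethylbenzyl)oxy]-4-hydroxy-6-[(2-heptyl-1,3-dioxolan-2-yl)methyl]benzoate | CCCCCCCC1(OCCO1)Cc1cc(O)cc(OCc2cc(C)cc(C)c2)c1C(=O)OC
F2 | step 10 | 2,4-bis(benzyloxy)-6-[(2-heptyl-1,3-dioxolan-2-yl)methyl]benzoyl chloride | CCCCCCCC1(OCCO1)Cc1cc(OCc2ccccc2)cc(OCc2ccccc2)c1C(=O)Cl
F3 | step 9 | potassium {3-[(3,5-dimethylbenzyl)oxy]-5-[(2-heptyl-1,3-dioxolan-2-yl)methyl]-4-(methoxycarbonyl)phenyl}trifluoroborate | CCCCCCCC1(OCCO1)Cc1cc([B-](F)(F)F)cc(OCc2cc(C)cc(C)c2)c1C(=O)OC.[K+]
F4 | step 5 | 2,4-bis(benzyloxy)-6-methylbenzoic acid | Cc1cc(OCc2ccccc2)cc(OCc2ccccc2)c1C(=O)O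
F5 | step 5 | prop-2-en-1-yl 2,4-bis(benzyloxy)-6-methylbenzoate | Cc1cc(OCc2ccccc2)cc(OCc2ccccc2)c1C(=O)OCC=C
F6 | step 5 | prop-2-en-1-yl 2,4-bis(benzyloxy)-6-(2-oxononyl)benzoate | CCCCCCCC(=O)Cc1cc(OCc2ccccc2)cc(OCc2ccccc2)c1C(=O)OCC=C
F7 | step 5 | prop-2-en-1-yl 2,4-bis(benzyloxy)-6-[(2-heptyl-1,3-dioxolan-2-yl)methyl]benzoate | CCCCCCCC1(OCCO1)Cc1cc(OCc2ccccc2)cc(OCc2ccccc2)c1C(=O)OCC=C
F8 | step 11 | 3-[(3,5-dimethylbenzyl)oxy]-4-(methoxycarbonyl)-5-(2-oxononyl)phenyl 2,4-bis(benzyloxy)-6-(2-oxononyl)benzoate | CCCCCCCC(=O)Cc1cc(OCc2ccccc2)cc(OCc2ccccc2)c1C(=O)Oc1cc(OCc2cc(C)cc(C)c2)c(C(=O)OC)c(CC(=O)CCCCCCC)c1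
A1 | alternative 1 | 3-hydroxy-5-[(2-heptyl-1,3-dioxolan-2-yl)methyl]-4-(methoxycarbonyl)phenyl 2,4-dihydroxy-6-[(2-heptyl-1,3-dioxolan-2-yl)methyl]benzoate (identical with 15) | CCCCCCCC1(OCCO1)Cc1cc(O)cc(O)c1C(=O)Oc1cc(O)c(C(=O)OC)c(CC2(CCCCCCC)OCCO2)c1
A2 | alternative 1 | 3-hydroxy-5-[(2-heptyl-1,3-dioxolan-2-yl)methyl]-4-(methoxycarbonyl)phenyl 8-(2-heptyl-1,3-dioxolan-2-yl)-3,5,7-trioxooctanoate | CCCCCCCC1(OCCO1)CC(=O)CC(=O)CC(=O)CC(=O)Oc1cc(O)c(C(=O)OC)c(CC2(CCCCCCC)OCCO2)c1
A3 | alternative 1 | methyl 2,4-dihydroxy-6-[(2-heptyl-1,3-dioxolan-2-yl)methyl]benzoate | CCCCCCCC1(OCCO1)Cc1cc(O)cc(O)c1C(=O)OC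
A4 | alternative 2 | methyl 2,4-bis(benzyloxy)-6-(2-methoxy-2-oxoethyl)benzoate (dimethyl 3,5-bis(benzyloxy)homophthalate) | COC(=O)Cc1cc(OCc2ccccc2)cc(OCc2ccccc2)c1C(=O)OC
A5 | alternative 2 | 3,5-bis(benzyloxy)-2-(trimethylsilyl)phenyl trifluoromethanesulfonate | C[Si](C)(C)c1c(OCc2ccccc2)cc(OCc2ccccc2)cc1OS(=O)(=O)C(F)(F)F
A6 | alternative 2 | dimethyl malonate | COC(=O)CC(=O)OC
A7 | alternative 3 | 3-methoxy-4-(methoxycarbonyl)-5-[(2-heptyl-1,3-dioxolan-2-yl)methyl]phenyl 4-hydroxy-2-methoxy-6-[(2-heptyl-1,3-dioxolan-2-yl)methyl]benzoate | CCCCCCCC1(OCCO1)Cc1cc(O)cc(OC)c1C(=O)Oc1cc(OC)c(C(=O)OC)c(CC2(CCCCCCC)OCCO2)c1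
A8 | alternative 3 | 3-methoxy-4-(methoxycarbonyl)-5-[(2-heptyl-1,3-dioxolan-2-yl)methyl]phenyl 4-(2-heptyl-1,3-dioxolan-2-yl)but-2-ynoate | CCCCCCCC1(OCCO1)CC#CC(=O)Oc1cc(OC)c(C(=O)OC)c(CC2(CCCCCCC)OCCO2)c1
A9 | alternative 3 | 1,1-dimethoxy-3-(trimethylsilyloxy)buta-1,3-diene | COC(OC)=CC(=C)O[Si](C)(C)C
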